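Ring A (C1–C5, C10) holds the gem-dimethyl carbon C4 and the methyl-bearing C10 on either side of C5. Deleting C5 from the ring leaves a 1,2,2-trimethylcyclopentane, the carbon frame of camphoric acid. Everything rests on re-inserting C5. Formolysis of a C5 mesylate makes C4 migrate from C10 to C5, turning the cyclopentane into ring A. The C10 cation is taken by the (E)-C8=C9 alkene to close ring B, and formic acid caps C8. One operation thus sets C5, C10, C9 and C8 and installs the formate. The precursor is a monocyclic mesylate: a (S)-1,2,2-trimethylcyclopentyl carbinol carrying a citronellate-derived chain.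

Key step: step 11

Remark: labdane numbering (C1 to C20) is used for the target and, in anticipation, for the carbons of its precursors. (1S,3R)-(−)-Camphoric acid and (S)-(−)-citronellic acid are assumed to be bought as single enantiomers.

Step 1
Reactants: 1 (1S,3R)-(−)-camphoric acid
Product: 2 (1S,3R)-3-(methoxycarbonyl)-1,2,2-trimethylcyclopentane-1-carboxylic acid
Conditions: MeOH, H2SO4 (cat.), reflux
Reagents that add atoms: methanol, CO
Why: Fischer esterification should touch only the secondary carboxyl, because the tertiary carboxyl sits between a quaternary ring carbon and the gem-dimethyl carbon and is too hindered; no stereocentre is affected.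

Step 2
Reactants: 2 (1S,3R)-3-(methoxycarbonyl)-1,2,2-trimethylcyclopentane-1-carboxylic acid
Product: 4 methyl (1R,3S)-3-acetyl-2,2,3-trimethylcyclopentane-1-carboxylate, via acid chloride 3 (not isolated)
Conditions: (COCl)2, DMF (cat.), CH2Cl2, 0 °C to rt, concentrate; then MeMgBr (1.1 equiv), CuCl (5 mol %), THF, −20 °C
Reagents that add atoms: oxalyl chloride, O=C(Cl)C(=O)Cl (chlorine of 3 only); methylmagnesium bromide, C[Mg]Br
Why: Copper-catalysed acylation of a Grignard reagent by a hindered acid chloride should stop at the ketone, since the acid chloride reacts far faster than the methyl ester or the congested product ketone.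

Step 3
Reactants: 4 methyl (1R,3S)-3-acetyl-2,2,3-trimethylcyclopentane-1-carboxylate
Product: 5 (1R,3S)-3-acetyl-2,2,3-trimethylcyclopentane-1-carboxylic acid
Conditions: LiOH, THF/MeOH/H2O, rt; then 1 M HCl
Reagents that add atoms: lithium hydroxide, [Li+].[OH-]
Why: Saponification of the unhindered secondary ester; any epimerisation next to the carboxyl is harmless because that centre becomes CH2 in step 4.

Step 4
Reactants: 5 (1R,3S)-3-acetyl-2,2,3-trimethylcyclopentane-1-carboxylic acid
Product: 6 1-[(1S)-1,2,2-trimethylcyclopentyl]ethan-1-one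
Conditions: 9-mesityl-10-phenylacridinium tetrafluoroborate (5 mol %), PhSSPh (10 mol %), iPr2NEt (20 mol %), CF3CH2OH, 450 nm LED, rt
Reagents that add atoms: none
Why: Photoredox hydrodecarboxylation, in which the excited acridinium oxidises the carboxylate, CO2 is lost and the secondary ring radical takes hydrogen from thiophenol, leaves the quaternary stereocentre (future C10) untouched.

Step 5
Reactants: 7 (S)-(−)-citronellic acid
Product: 8 benzyl (3S)-3,7-dimethyloct-6-enoate
Conditions: BnBr, K2CO3, DMF, rt
Reagents that add atoms: benzyl bromide, BrCc1ccccc1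
Why: Carboxylate O-alkylation installs an ester that survives enolate, borane, sulfonylation and formic acid conditions and can be removed at the end under neutral conditions.

Step 6
Reactants: 8 benzyl (3S)-3,7-dimethyloct-6-enoate
Product: 9 benzyl (3S,6E)-8-hydroxy-3,7-dimethyloct-6-enoate
Conditions: SeO2 (cat.), tBuOOH, salicylic acid (cat.), CH2Cl2, 0 °C to rt
Reagents that add atoms: tert-butyl hydroperoxide, CC(C)(C)OO
Why: Riley allylic oxidation (ene reaction, then [2,3]-sigmatropic shift) places oxygen on the methyl group trans to the chain and so fixes the (E)-geometry of the later C8=C9 alkene.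

Step 7
Reactants: 9 benzyl (3S,6E)-8-hydroxy-3,7-dimethyloct-6-enoate
Product: 10 benzyl (3S,6E)-8-bromo-3,7-dimethyloct-6-enoate
Conditions: CBr4, PPh3, CH2Cl2, 0 °C
Reagents that add atoms: carbon tetrabromide, BrC(Br)(Br)Br
Why: The Appel reaction converts the primary allylic alcohol to the bromide under neutral conditions, without allylic transposition or loss of alkene geometry.

Step 8
Reactants: 6 1-[(1S)-1,2,2-trimethylcyclopentyl]ethan-1-one; 10 benzyl (3S,6E)-8-bromo-3,7-dimethyloct-6-enoate
Product: 12 benzyl (3S,6E)-3,7-dimethyl-10-oxo-10-[(1S)-1,2,2-trimethylcyclopentyl]dec-6-enoate, via lithium enolate 11 (not isolated)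
Conditions: LiN(iPr)2 (LDA), THF, −78 °C; then 10, −78 °C to 0 °C
Reagents that add atoms: lithium diisopropylamide, [Li+].CC(C)[N-]C(C)C (lithium of 11 only)
Why: Lithium enolate alkylation (SN2 at a primary allylic bromide) forms the C6–C7 bond; 6 can enolise only toward its methyl group because the other α-carbon is quaternary, and no stereocentre or alkene is disturbed.

Step 9
Reactants: 12 benzyl (3S,6E)-3,7-dimethyl-10-oxo-10-[(1S)-1,2,2-trimethylcyclopentyl]dec-6-enoate
Product: 14 benzyl (3S,6E,10S)-10-hydroxy-3,7-dimethyl-10-[(1S)-1,2,2-trimethylcyclopentyl]dec-6-enoate, via catechol borate 13 (not isolated)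
Conditions: (R)-2-methyl-CBS-oxazaborolidine [(R)-1-methyl-3,3-diphenyltetrahydro-1H,3H-pyrrolo[1,2-c][1,3,2]oxazaborole] (20 mol %), catecholborane, toluene, −40 °C to −20 °C; aqueous work-up
Reagents that add atoms: catecholborane, B1Oc2ccccc2O1 (boron and catecholate of 13 only)
Why: Corey–Bakshi–Shibata reduction, in which the catalyst tells the tert-alkyl group from the primary alkyl chain as it does for pinacolone, should give the (10S)-carbinol (C5 of the labdane) with the (R)-catalyst, and catecholborane spares alkene and ester.

Step 10
Reactants: 14 benzyl (3S,6E,10S)-10-hydroxy-3,7-dimethyl-10-[(1S)-1,2,2-trimethylcyclopentyl]dec-6-enoate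
Product: 15 benzyl (3S,6E,10S)-10-(methanesulfonyloxy)-3,7-dimethyl-10-[(1S)-1,2,2-trimethylcyclopentyl]dec-6-enoate
Conditions: MsCl, NEt3, CH2Cl2, −20 °C to 0 °C; cold aqueous work-up, used without chromatography
Reagents that add atoms: methanesulfonyl chloride, CS(=O)(=O)Cl
Why: Mesylation through sulfene, an electrophile small enough to reach the neopentyl-type hydroxyl, leaves the C–O bond intact, so the configuration at C5 is retained.

Step 11
Reactants: 15 benzyl (3S,6E,10S)-10-(methanesulfonyloxy)-3,7-dimethyl-10-[(1S)-1,2,2-trimethylcyclopentyl]dec-6-enoate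
Product: 18 benzyl (13S)-8α-formyloxylabdan-15-oate, via ring-expanded C10 cation 16 (not isolated), via bicyclic C8 cation 17 (not isolated)
Conditions: anhydrous HCOOH/CH2Cl2 (4:1), HCOONa (3 equiv), 0 °C to 25–40 °C
Reagents that add atoms: formic acid, O=CO
Why: Ionisation of the hindered secondary mesylate is assisted by the anti-periplanar C10–C4 bond, so C4 shifts from C10 to C5 (Wagner–Meerwein 1,2-alkyl shift, cyclopentylcarbinyl to cyclohexyl) and the five-membered ring C10–C1–C2–C3–C4 becomes ring A with a tertiary cation at C10 (16), after which the C8=C9 alkene attacks C10 and formic acid captures the tertiary C8 cation (17). The closest known reaction types are the solvolytic ring expansion of 1-alkylcyclopentylcarbinyl sulfonates and the formolytic cation–olefin cyclisation of alkenyl sulfonates, including the acid cyclisation of monocyclic cyclogeranyl-type cations to the trans-decalins of the drimane and labdane series. Ring A is not closed but enlarged by one carbon, while ring B closes in a 6-endo-trig cation–olefin mode (bond C10–C9) through a chair-like transition state. C5 is set by inversion, since C4 enters anti to the mesylate placed in step 9; C10 is set by inversion of the camphoric-acid-derived quaternary centre, since C9 attacks the lobe anti to the departing C4, which gives the trans ring fusion; C9 follows from the (E)-alkene geometry in the chair; C8 follows from anti addition, with formic acid entering equatorially on the α face because the β face is screened by the axial C10 methyl. The step needs migration of C4 rather than of C1 or the methyl group, which is secured by the much higher migratory aptitude of a tert-alkyl carbon, by relief of the strain between the two adjacent quaternary carbons and by loss of cyclopentane strain. The formate buffer keeps the liberated sulfonic acid from re-ionising the tertiary formate and from protonating the alkene before ionisation.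

Step 12
Reactants: 18 benzyl (13S)-8α-formyloxylabdan-15-oate
Product: 19 (13S)-8α-formyloxylabdan-15-oic acid (CNP0465436.1; 5S,8R,9R,10S,13S)
Conditions: H2 (1 atm), 10% Pd/C, EtOAc, rt
Reagents that add atoms: none
Why: Hydrogenolysis of the benzyl ester is neutral, so the acid- and base-labile tertiary formate survives, and no alkene remains to be reduced.

Compound list
1 | (1S,3R)-(−)-camphoric acid | OC(=O)[C@@]1(C)CC[C@@H](C(=O)O)C1(C)C | starting material
2 | (1S,3R)-3-(methoxycarbonyl)-1,2,2-trimethylcyclopentane-1-carboxylic acid | OC(=O)[C@@]1(C)CC[C@@H](C(=O)OC)C1(C)C | intermediate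
3 | methyl (1R,3S)-3-(chlorocarbonyl)-2,2,3-trimethylcyclopentane-1-carboxylate (not isolated) | ClC(=O)[C@@]1(C)CC[C@@H](C(=O)OC)C1(C)C | intermediate
4 | methyl (1R,3S)-3-acetyl-2,2,3-trimethylcyclopentane-1-carboxylate | CC(=O)[C@@]1(C)CC[C@@H](C(=O)OC)C1(C)C | intermediate
5 | (1R,3S)-3-acetyl-2,2,3-trimethylcyclopentane-1-carboxylic acid | CC(=O)[C@@]1(C)CC[C@@H](C(=O)O)C1(C)C | intermediate
6 | 1-[(1S)-1,2,2-trimethylcyclopentyl]ethan-1-one | CC(=O)[C@@]1(C)CCCC1(C)C | intermediate
7 | (S)-(−)-citronellic acid, (3S)-3,7-dimethyloct-6-enoic acid | C[C@@H](CCC=C(C)C)CC(=O)O | starting material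
8 | benzyl (3S)-3,7-dimethyloct-6-enoate | C[C@@H](CCC=C(C)C)CC(=O)OCc1ccccc1 | intermediate
9 | benzyl (3S,6E)-8-hydroxy-3,7-dimethyloct-6-enoate | C[C@@H](CC/C=C(\C)CO)CC(=O)OCc1ccccc1 | intermediate
10 | benzyl (3S,6E)-8-bromo-3,7-dimethyloct-6-enoate | C[C@@H](CC/C=C(\C)CBr)CC(=O)OCc1ccccc1 | intermediate
11 | lithium enolate of 6 (not isolated) | [Li+].C=C([O-])[C@@]1(C)CCCC1(C)C | intermediate
12 | benzyl (3S,6E)-3,7-dimethyl-10-oxo-10-[(1S)-1,2,2-trimethylcyclopentyl]dec-6-enoate | C[C@@H](CC/C=C(\C)CCC(=O)[C@@]1(C)CCCC1(C)C)CC(=O)OCc1ccccc1 | intermediate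
13 | catechol borate (1,3,2-benzodioxaborol-2-yl ether) of 14 (not isolated) | C[C@@H](CC/C=C(\C)CC[C@H](OB1Oc2ccccc2O1)[C@@]1(C)CCCC1(C)C)CC(=O)OCc1ccccc1 | intermediate
14 | benzyl (3S,6E,10S)-10-hydroxy-3,7-dimethyl-10-[(1S)-1,2,2-trimethylcyclopentyl]dec-6-enoate | C[C@@H](CC/C=C(\C)CC[C@H](O)[C@@]1(C)CCCC1(C)C)CC(=O)OCc1ccccc1 | intermediate
15 | benzyl (3S,6E,10S)-10-(methanesulfonyloxy)-3,7-dimethyl-10-[(1S)-1,2,2-trimethylcyclopentyl]dec-6-enoate | C[C@@H](CC/C=C(\C)CC[C@H](OS(C)(=O)=O)[C@@]1(C)CCCC1(C)C)CC(=O)OCc1ccccc1 | intermediate
16 | ring-expanded monocyclic C10 cation, 2-substituted 1,3,3-trimethylcyclohexyl cation (not isolated) | C[C@@H](CC/C=C(\C)CC[C@@H]1[C+](C)CCCC1(C)C)CC(=O)OCc1ccccc1 | intermediate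
17 | bicyclic labdan-8-yl cation (not isolated) | C[C@@H](CC[C@@H]1[C@@]2(C)CCCC(C)(C)[C@@H]2CC[C+]1C)CC(=O)OCc1ccccc1 | intermediate
18 | benzyl (13S)-8α-formyloxylabdan-15-oate | C[C@@H](CC[C@@H]1[C@@]2(C)CCCC(C)(C)[C@@H]2CC[C@@]1(C)OC=O)CC(=O)OCc1ccccc1 | intermediate
19 | (13S)-8α-formyloxylabdan-15-oic acid (CNP0465436.1) | C[C@@H](CC[C@@H]1[C@@]2(C)CCCC(C)(C)[C@@H]2CC[C@@]1(C)OC=O)CC(=O)O | target

Total step count: 12. Longest linear sequence: 9 (steps 1–4 and 8–12).

Steps most likely to fail

Step 11. Three processes threaten the cascade. Proton loss from the C10 or C8 cation may outrun ring closure or formate capture. The tertiary formate may re-ionise in the acidic medium. Migration of C1 or of the methyl group may compete with migration of C4. The fallback sets out from 15 and comes back at 18. It decouples the formate from the cascade. Mesylate 15 is ionised in hexafluoroisopropanol/water buffered with 2,6-lutidine. Water then ends the same ring expansion and cyclisation and should give the tertiary alcohol benzyl labdanolate F1, which does not re-ionise under the buffer. This alcohol is formylated in a separate operation with acetic formic anhydride and pyridine to give 18.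

Step 9. Hydride transfer to the very hindered carbonyl may be slow. Facial selectivity may be poor if the adjacent quaternary centre opposes the catalyst. The fallback sets out from 12 and comes back at 14. Catalyst control is given up. Reduction with NaBH4 and CeCl3·7H2O in MeOH at 0 °C should give 14 together with its C5 epimer, the (10R)-alcohol F2. The two are diastereomers and are separated by chromatography. The unwanted epimer is re-oxidised with Dess–Martin periodinane to 12 and recycled.

Step 10. Sulfonylation of the neopentyl-type carbinol may be incomplete, or the strained mesylate may ionise prematurely during work-up. The fallback sets out from 14 and comes back at 18. Activation and ionisation are merged in one flask. Tf2O and 2,6-di-tert-butyl-4-methylpyridine in CH2Cl2 at −78 °C should give the triflate F3, which is not isolated. Formic acid is then added at −78 °C and the mixture is warmed slowly. This should trigger the same C4 shift, ring B closure and formate capture at a temperature where the tertiary formate is stable.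

Further compounds
F1 | step 11 | benzyl (13S)-8α-hydroxylabdan-15-oate (benzyl labdanolate) | C[C@@H](CC[C@@H]1[C@@]2(C)CCCC(C)(C)[C@@H]2CC[C@@]1(C)O)CC(=O)OCc1ccccc1
F2 | step 9 | benzyl (3S,6E,10R)-10-hydroxy-3,7-dimethyl-10-[(1S)-1,2,2-trimethylcyclopentyl]dec-6-enoate | C[C@@H](CC/C=C(\C)CC[C@@H](O)[C@@]1(C)CCCC1(C)C)CC(=O)OCc1ccccc1
F3 | step 10 | benzyl (3S,6E,10S)-3,7-dimethyl-10-(trifluoromethanesulfonyloxy)-10-[(1S)-1,2,2-trimethylcyclopentyl]dec-6-enoate | C[C@@H](CC/C=C(\C)CC[C@H](OS(=O)(=O)C(F)(F)F)[C@@]1(C)CCCC1(C)C)CC(=O)OCc1ccccc1
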